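**Retrosynthetic overview**
1. 27 ⇐ 26 ⇐ 25: the end game only unmasks C4 (1,3-dithiane → ketone) and three phenols (MOM ethers).
2. 25 ⇐ 21 + 19 in one pot: the C8–H/C8a–F pair of ring A becomes a C8–C8a aryne, the C2 alkoxide closes ring C at C8a (O1–C8a), and the resulting C8 aryllithium is alkylated by (S)-lavandulyl iodide (C8–C1'').
3. Enabling feature: on ring A, O1 sits on C8a and the side-chain carbon on the adjacent C8, C8 lies between O1 and the C7 methoxy oxygen, and O1 is tied to C4a through C2–C3–C4. This is the imprint of an O-nucleophile and a C-electrophile added across an aryne whose polarity the C7–OMe fixes.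
4. 21 ⇐ 4 + 11 (Corey–Seebach C3–C4 bond; C2 stereocentre from a CBS-derived (R)-epoxide); 19 ⇐ Evans deconjugative prenylation (side-chain stereocentre).
5. Ring order: rings A and B are bought as benzenes (1 and 5); ring C is the only ring of the target that is built, and it is closed in step 12; the dithiane ring is temporary.

Key step: step 12

Remark: flavanone numbering is used (O1, C2, C3, C4, C4a, C5–C8, C8a; ring B primed; C1'' is the side-chain CH2 on C8). The target is (2S) with an (R)-configured lavandulyl centre, which corresponds spatially to (S)-lavandulol.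

**Ring A fragment**

Step 1
Reactants: 1 2,6-difluoro-4-methoxybenzaldehyde
Product: 2 2-fluoro-6-hydroxy-4-methoxybenzaldehyde
Conditions: MeSO2CH2CH2OH (1.05 equiv), NaH (2.5 equiv), DMF, 0 °C → rt; then 1 M HCl
Reagents that add atoms: 2-(methylsulfonyl)ethanol CS(=O)(=O)CCO
Why: SNAr of one of the two equivalent, formyl-activated ortho fluorines by the alkoxide, then E1cB loss of methyl vinyl sulfone, gives the phenoxide, which deactivates the ring against a second substitution and avoids the deformylation that free hydroxide can cause.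

Step 2
Reactants: 2 2-fluoro-6-hydroxy-4-methoxybenzaldehyde
Product: 3 2-(1,3-dithian-2-yl)-3-fluoro-5-methoxyphenol
Conditions: HS(CH2)3SH, BF3·OEt2, CH2Cl2, 0 °C → rt
Reagents that add atoms: propane-1,3-dithiol SCCCS
Why: Lewis-acid-promoted dithioacetalization of the aldehyde, run on the free phenol because a MOM ether would not survive BF3 and thiol.

Step 3
Reactants: 3 2-(1,3-dithian-2-yl)-3-fluoro-5-methoxyphenol
Product: 4 2-[2-fluoro-4-methoxy-6-(methoxymethoxy)phenyl]-1,3-dithiane
Conditions: NaH, MOMCl, DMF, 0 °C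
Reagents that add atoms: chloromethyl methyl ether COCCl
Why: Williamson-type O-alkylation of the sodium phenoxide; MOM survives organolithiums, cannot migrate to an alkoxide and leaves with acid at the end.

**Ring B fragment**

Step 4
Reactants: 5 resorcinol
Product: 6 1,3-bis(methoxymethoxy)benzene
Conditions: NaH (2.2 equiv), MOMCl (2.2 equiv), DMF, 0 °C → rt
Reagents that add atoms: chloromethyl methyl ether COCCl
Why: Double Williamson-type O-alkylation; the two MOM ethers then direct the lithiation of step 5 to the carbon between them.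

Step 5
Reactants: 6 1,3-bis(methoxymethoxy)benzene; 7 2-chloro-N-methoxy-N-methylacetamide
Product: 9 1-[2,6-bis(methoxymethoxy)phenyl]-2-chloroethan-1-one, via aryllithium 8 (not isolated)
Conditions: n-BuLi, THF, 0 °C; then 7, −78 → 0 °C; aq NH4Cl
Reagents that add atoms: none
Why: Directed ortho-metalation between the two MOM ethers gives aryllithium 8, which acylates the Weinreb amide; the chelated tetrahedral adduct persists until work-up, so the chloroketone never meets the organolithium.

Step 6
Reactants: 9 1-[2,6-bis(methoxymethoxy)phenyl]-2-chloroethan-1-one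
Product: 11 (2R)-2-[2,6-bis(methoxymethoxy)phenyl]oxirane, via (1R)-chlorohydrin 10 (not isolated)
Conditions: (R)-1-methyl-3,3-diphenyltetrahydro-1H,3H-pyrrolo[1,2-c][1,3,2]oxazaborole ((R)-Me-CBS, 10 mol %), BH3·SMe2, THF, −20 °C; MeOH; then 2 M NaOH, rt
Reagents that add atoms: none
Why: Corey–Bakshi–Shibata reduction with the bulky 2,6-disubstituted aryl as the large and CH2Cl as the small substituent should give the (R)-chlorohydrin 10 (the facial sense that gives (S)-1-phenylethanol from acetophenone with this catalyst), which sets the future C2 centre; hydroxide then closes the oxirane by intramolecular Williamson displacement at CH2Cl without touching that centre.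

**Side-chain fragment**

Step 7
Reactants: 12 (4S)-4-benzyl-1,3-oxazolidin-2-one; 13 3-methylbut-2-enoyl chloride
Product: 14 (4S)-4-benzyl-3-(3-methylbut-2-enoyl)-1,3-oxazolidin-2-one
Conditions: n-BuLi, THF, −78 °C; then 13, −78 → 0 °C
Reagents that add atoms: none
Why: N-acylation of the lithiated oxazolidinone by the acid chloride, the standard entry to Evans imides.

Step 8
Reactants: 14 (4S)-4-benzyl-3-(3-methylbut-2-enoyl)-1,3-oxazolidin-2-one; 15 1-bromo-3-methylbut-2-ene
Product: 17 (4S)-4-benzyl-3-[(2S)-5-methyl-2-(prop-1-en-2-yl)hex-4-enoyl]-1,3-oxazolidin-2-one, via sodium (Z)-dienolate 16 (not isolated)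
Conditions: NaN(SiMe3)2, THF, −78 °C; then 15, −78 → −40 °C
Reagents that add atoms: none
Why: Evans asymmetric alkylation in its deconjugative form: γ-deprotonation gives the chelated (Z)-dienolate 16, which is alkylated at the α-carbon on the face away from the benzyl group, setting the side-chain stereocentre as (2S) and creating the isopropenyl group.

Step 9
Reactants: 17 (4S)-4-benzyl-3-[(2S)-5-methyl-2-(prop-1-en-2-yl)hex-4-enoyl]-1,3-oxazolidin-2-one
Product: 18 (S)-lavandulol
Conditions: LiBH4, MeOH (1 equiv), Et2O, 0 °C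
Reagents that add atoms: none
Why: Reductive cleavage of the imide by LiBH4 releases the primary alcohol and the recoverable auxiliary without touching the α-stereocentre or the alkenes.

Step 10
Reactants: 18 (S)-lavandulol
Product: 19 (S)-lavandulyl iodide
Conditions: PPh3, I2, imidazole, CH2Cl2, 0 °C → rt, dark
Reagents that add atoms: iodine II
Why: Appel-type iodination converts the primary alcohol into the iodide by SN2 at CH2 under non-acidic conditions, so the adjacent stereocentre and the homoallylic alkene are not involved.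

**Assembly and end game**

Step 11
Reactants: 4 2-[2-fluoro-4-methoxy-6-(methoxymethoxy)phenyl]-1,3-dithiane; 11 (2R)-2-[2,6-bis(methoxymethoxy)phenyl]oxirane
Product: 21 (1S)-1-[2,6-bis(methoxymethoxy)phenyl]-2-{2-[2-fluoro-4-methoxy-6-(methoxymethoxy)phenyl]-1,3-dithian-2-yl}ethan-1-ol, via lithiodithiane 20 (not isolated)
Conditions: LiN(i-Pr)2, THF, −78 °C; then 11, DMPU, −78 → −20 °C; aq NH4Cl
Reagents that add atoms: none
Why: Corey–Seebach umpolung: the amide base removes the dithiane C2–H, the most acidic proton, under equilibrating conditions at −78 °C where the fluoroarene cannot lose LiF, and lithiodithiane 20 opens the oxirane at its unhindered CH2 by SN2, so the carbinol centre is carried over unchanged (its descriptor becomes S only through the priority change).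

Step 12
Reactants: 21 (1S)-1-[2,6-bis(methoxymethoxy)phenyl]-2-{2-[2-fluoro-4-methoxy-6-(methoxymethoxy)phenyl]-1,3-dithian-2-yl}ethan-1-ol; 19 (S)-lavandulyl iodide
Product: 25 (2S)-2-[2,6-bis(methoxymethoxy)phenyl]-7-methoxy-5-(methoxymethoxy)-8-[(2R)-5-methyl-2-(prop-1-en-2-yl)hex-4-en-1-yl]spiro[chromane-4,2'-[1,3]dithiane], via C8-lithiated alkoxide 22 (not isolated), via aryne alkoxide 23 (not isolated), via C8 aryllithium 24 (not isolated)
Conditions: n-BuLi (2.1 equiv), THF (0.02 M), −78 °C; warm to −20 °C; then CuI·2LiCl (10 mol %), 19, DMPU, −20 °C → rt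
Reagents that add atoms: none
Why: Proposed new method: the first equivalent of n-BuLi makes the C2 lithium alkoxide and the second removes C8–H, the one ring proton flanked by F and OMe, to give 22; on warming, 22 loses LiF to the C8–C8a aryne 23, the tethered alkoxide adds to C8a (O1–C8a bond) to give the C8 aryllithium 24, and 24 is alkylated at the CH2–I carbon of 19 by copper-catalysed SN2 substitution (C8–C1'' bond). The closest known reaction types are the benzyne ring closure of 3-(3-halophenyl)propan-1-olates to chromans and the ortho-lithiation/LiF-loss/O-cyclization of N-acyl-3-fluoroanilines to 7-lithiobenzoxazoles that are then quenched with electrophiles, together with the alkylation of 2,6-dialkoxyphenyllithiums by primary halides; what is new is their combination with an alkoxide as internal nucleophile and an sp3 iodide as the trap. Ring C is closed by an anionic 6-exo-dig addition of oxygen to the aryne carbon C8a. No stereocentre is formed: C2 (from 11) is an alkoxide and then an ether carbon, the side-chain centre (from 19) is β to the reacting carbon, and neither is touched. The step needs lithiation at C8 rather than at C6 or on ring B (secured at −78 °C by the joint acidifying effect of F and OMe, the other sites having only ether neighbours), addition of oxygen to C8a rather than C8 (the three-atom tether from C4a can only reach C8a, and the C7 methoxy group independently directs nucleophiles to the distal aryne carbon and stabilizes the C8 anion) and substitution rather than elimination on 19 (copper catalysis); the dithiane keeps C4 inert to n-BuLi, cannot itself reach C8a except through a four-membered ring, and is the reason the aryne, not an SNAr, is the mode of C–O bond formation.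

Step 13
Reactants: 25 (2S)-2-[2,6-bis(methoxymethoxy)phenyl]-7-methoxy-5-(methoxymethoxy)-8-[(2R)-5-methyl-2-(prop-1-en-2-yl)hex-4-en-1-yl]spiro[chromane-4,2'-[1,3]dithiane]
Product: 26 (2S)-2-[2,6-bis(methoxymethoxy)phenyl]-7-methoxy-5-(methoxymethoxy)-8-[(2R)-5-methyl-2-(prop-1-en-2-yl)hex-4-en-1-yl]chroman-4-one
Conditions: MeI, CaCO3, MeCN/H2O (4:1), 45 °C
Reagents that add atoms: water O
Why: Alkylative dithiane hydrolysis: S-methylation gives a sulfonium leaving group, the thionium ion stabilized by the trioxygenated ring A is captured by water, and the CaCO3 buffer spares the MOM ethers, the two alkenes and the C2 centre.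

Step 14
Reactants: 26 (2S)-2-[2,6-bis(methoxymethoxy)phenyl]-7-methoxy-5-(methoxymethoxy)-8-[(2R)-5-methyl-2-(prop-1-en-2-yl)hex-4-en-1-yl]chroman-4-one
Product: 27 exiguaflavanone B
Conditions: HCl (1.25 M in MeOH), 0 °C → rt
Reagents that add atoms: none
Why: Acid-catalysed transacetalization removes the three MOM groups as dimethoxymethane; the 5-O-MOM group peri to the carbonyl and the ring-B groups should leave at or below room temperature, where the alkenes (which have no free ortho phenol to cyclize onto) and the C2 centre should survive.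

**Compound list**
1 | 2,6-difluoro-4-methoxybenzaldehyde | COc1cc(F)c(C=O)c(F)c1 | starting material
2 | 2-fluoro-6-hydroxy-4-methoxybenzaldehyde | COc1cc(O)c(C=O)c(F)c1 | intermediate
3 | 2-(1,3-dithian-2-yl)-3-fluoro-5-methoxyphenol | COc1cc(O)c(C2SCCCS2)c(F)c1 | intermediate
4 | 2-[2-fluoro-4-methoxy-6-(methoxymethoxy)phenyl]-1,3-dithiane | COCOc1cc(OC)cc(F)c1C1SCCCS1 | intermediate
5 | resorcinol | Oc1cccc(O)c1 | starting material
6 | 1,3-bis(methoxymethoxy)benzene | COCOc1cccc(OCOC)c1 | intermediate
7 | 2-chloro-N-methoxy-N-methylacetamide | CON(C)C(=O)CCl | starting material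
8 | 2-lithio-1,3-bis(methoxymethoxy)benzene | [Li]c1c(OCOC)cccc1OCOC | intermediate
9 | 1-[2,6-bis(methoxymethoxy)phenyl]-2-chloroethan-1-one | COCOc1cccc(OCOC)c1C(=O)CCl | intermediate
10 | (1R)-1-[2,6-bis(methoxymethoxy)phenyl]-2-chloroethan-1-ol | O[C@H](c1c(OCOC)cccc1OCOC)CCl | intermediate
11 | (2R)-2-[2,6-bis(methoxymethoxy)phenyl]oxirane | O1[C@H](c2c(OCOC)cccc2OCOC)C1 | intermediate
12 | (4S)-4-benzyl-1,3-oxazolidin-2-one | O=C1N[C@@H](Cc2ccccc2)CO1 | starting material
13 | 3-methylbut-2-enoyl chloride | CC(C)=CC(=O)Cl | starting material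
14 | (4S)-4-benzyl-3-(3-methylbut-2-enoyl)-1,3-oxazolidin-2-one | CC(C)=CC(=O)N1[C@@H](Cc2ccccc2)COC1=O | intermediate
15 | 1-bromo-3-methylbut-2-ene (prenyl bromide) | CC(C)=CCBr | starting material
16 | sodium (Z)-dienolate of 14 | [Na]O/C(=C\C(C)=C)N1[C@@H](Cc2ccccc2)COC1=O | intermediate
17 | (4S)-4-benzyl-3-[(2S)-5-methyl-2-(prop-1-en-2-yl)hex-4-enoyl]-1,3-oxazolidin-2-one | C=C(C)[C@H](CC=C(C)C)C(=O)N1[C@@H](Cc2ccccc2)COC1=O | intermediate
18 | (S)-lavandulol, (2S)-5-methyl-2-(prop-1-en-2-yl)hex-4-en-1-ol | C=C(C)[C@H](CC=C(C)C)CO | intermediate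
19 | (S)-lavandulyl iodide, (2S)-1-iodo-5-methyl-2-(prop-1-en-2-yl)hex-4-ene | C=C(C)[C@H](CC=C(C)C)CI | intermediate
20 | 2-lithio-2-[2-fluoro-4-methoxy-6-(methoxymethoxy)phenyl]-1,3-dithiane | [Li]C1(SCCCS1)c1c(F)cc(OC)cc1OCOC | intermediate
21 | (1S)-1-[2,6-bis(methoxymethoxy)phenyl]-2-{2-[2-fluoro-4-methoxy-6-(methoxymethoxy)phenyl]-1,3-dithian-2-yl}ethan-1-ol | O[C@H](c1c(OCOC)cccc1OCOC)CC1(SCCCS1)c1c(F)cc(OC)cc1OCOC | intermediate
22 | lithium alkoxide of 21 lithiated at C8 | [Li]O[C@H](c1c(OCOC)cccc1OCOC)CC1(SCCCS1)c1c(F)c([Li])c(OC)cc1OCOC | intermediate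
23 | C8–C8a aryne lithium alkoxide | [Li]O[C@H](c1c(OCOC)cccc1OCOC)CC1(SCCCS1)C1=C(OCOC)C=C(OC)C#C1 | intermediate
24 | (2S)-2-[2,6-bis(methoxymethoxy)phenyl]-8-lithio-7-methoxy-5-(methoxymethoxy)spiro[chromane-4,2'-[1,3]dithiane] | [Li]c1c(OC)cc(OCOC)c2c1O[C@H](c1c(OCOC)cccc1OCOC)CC21SCCCS1 | intermediate
25 | (2S)-2-[2,6-bis(methoxymethoxy)phenyl]-7-methoxy-5-(methoxymethoxy)-8-[(2R)-5-methyl-2-(prop-1-en-2-yl)hex-4-en-1-yl]spiro[chromane-4,2'-[1,3]dithiane] | C=C(C)[C@H](CC=C(C)C)Cc1c(OC)cc(OCOC)c2c1O[C@H](c1c(OCOC)cccc1OCOC)CC21SCCCS1 | intermediate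
26 | (2S)-2-[2,6-bis(methoxymethoxy)phenyl]-7-methoxy-5-(methoxymethoxy)-8-[(2R)-5-methyl-2-(prop-1-en-2-yl)hex-4-en-1-yl]chroman-4-one | C=C(C)[C@H](CC=C(C)C)Cc1c(OC)cc(OCOC)c2c1O[C@H](c1c(OCOC)cccc1OCOC)CC2=O | intermediate
27 | exiguaflavanone B, (2S)-2-(2,6-dihydroxyphenyl)-5-hydroxy-7-methoxy-8-[(2R)-5-methyl-2-(prop-1-en-2-yl)hex-4-en-1-yl]chroman-4-one | C=C(C)[C@H](CC=C(C)C)Cc1c(OC)cc(O)c2c1O[C@H](c1c(O)cccc1O)CC2=O | target

**Totals**
Total step count: 14.
Longest linear sequence: 7 steps (steps 1, 2, 3, 11, 12, 13, 14; the ring-B line 4, 5, 6, 11–14 and the side-chain line 7, 8, 9, 10, 12–14 are equally long).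

**Three steps most likely to fail**

Step 12 (Proposed new method). What may go wrong: lithiation at a site other than C8, capture of the aryne by other anions in solution before the lithium alkoxide closes the ring, or elimination instead of substitution on the β-branched iodide.
Fallback, from 21 back to 26: lithiation as in step 12 but iodination at −78 °C with 1,2-diiodoethane, before any LiF is lost, should give the C8 iodide F1 (directed ortho-metalation/iodination). MeI/CaCO3 as in step 13 then unmasks the ketone to give the β-hydroxy ketone F2. Its C4 carbonyl now activates the ortho C8a–F bond, so NaH in THF at 0 °C should close ring C through the same O1–C8a bond by intramolecular SNAr (addition–elimination) to the 8-iodoflavanone F3. Negishi coupling of F3 with (S)-lavandulylzinc chloride F4 (from 19: t-BuLi, Et2O, −78 °C; then ZnCl2), with Pd(OAc)2 and 2-dicyclohexylphosphino-2',6'-dimethoxybiphenyl in THF, should give 26, where the route is rejoined before step 14.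

Step 11. What may go wrong: the tertiary, doubly ortho-substituted dithianyl carbanion may open the aryl oxirane too slowly, so that proton transfer and decomposition of the sensitive epoxide take over.
Fallback, from 4 back to 21: lithiodithiane 20 is alkylated with ethylene oxide (an unhindered electrophile; THF, −78 → 0 °C) to give the primary alcohol F5. Parikh–Doering oxidation (SO3·pyridine, DMSO, Et3N) gives the aldehyde F6. Addition of aryllithium 8 (made as in step 5) at −78 °C gives the racemic carbinol F7, and a second Parikh–Doering oxidation gives the ketone F8. Corey–Bakshi–Shibata reduction with the (R)-oxazaborolidine of step 6 (aryl large, CH2 small) should then return 21.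

Step 14. What may go wrong: acid-promoted addition to the side-chain alkenes, and erosion of the C2 configuration by reversible opening of ring C once the ring-B phenols are free next to the C4 carbonyl.
Fallback, from 25 to 27: the order of unmasking is reversed. The three MOM ethers are removed first at the dithiane stage (HCl in MeOH, 0 °C) to give the triphenol F9, which has no C4 carbonyl and therefore no chalcone pathway. Neutral MeI/CaCO3 hydrolysis of the dithiane, as in step 13, should then give 27 directly.

**Further compounds**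
F1 | step 12 | (1S)-1-[2,6-bis(methoxymethoxy)phenyl]-2-{2-[2-fluoro-3-iodo-4-methoxy-6-(methoxymethoxy)phenyl]-1,3-dithian-2-yl}ethan-1-ol | O[C@H](c1c(OCOC)cccc1OCOC)CC1(SCCCS1)c1c(F)c(I)c(OC)cc1OCOC
F2 | step 12 | (3S)-3-[2,6-bis(methoxymethoxy)phenyl]-1-[2-fluoro-3-iodo-4-methoxy-6-(methoxymethoxy)phenyl]-3-hydroxypropan-1-one | O[C@H](c1c(OCOC)cccc1OCOC)CC(=O)c1c(F)c(I)c(OC)cc1OCOC
F3 | step 12 | (2S)-2-[2,6-bis(methoxymethoxy)phenyl]-8-iodo-7-methoxy-5-(methoxymethoxy)chroman-4-one | Ic1c(OC)cc(OCOC)c2c1O[C@H](c1c(OCOC)cccc1OCOC)CC2=O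
F4 | step 12 | (S)-lavandulylzinc chloride, [(2S)-5-methyl-2-(prop-1-en-2-yl)hex-4-en-1-yl]zinc chloride | C=C(C)[C@H](CC=C(C)C)C[Zn]Cl
F5 | step 11 | 2-{2-[2-fluoro-4-methoxy-6-(methoxymethoxy)phenyl]-1,3-dithian-2-yl}ethan-1-ol | OCCC1(SCCCS1)c1c(F)cc(OC)cc1OCOC
F6 | step 11 | {2-[2-fluoro-4-methoxy-6-(methoxymethoxy)phenyl]-1,3-dithian-2-yl}acetaldehyde | O=CCC1(SCCCS1)c1c(F)cc(OC)cc1OCOC
F7 | step 11 | racemic 1-[2,6-bis(methoxymethoxy)phenyl]-2-{2-[2-fluoro-4-methoxy-6-(methoxymethoxy)phenyl]-1,3-dithian-2-yl}ethan-1-ol | OC(c1c(OCOC)cccc1OCOC)CC1(SCCCS1)c1c(F)cc(OC)cc1OCOC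
F8 | step 11 | 1-[2,6-bis(methoxymethoxy)phenyl]-2-{2-[2-fluoro-4-methoxy-6-(methoxymethoxy)phenyl]-1,3-dithian-2-yl}ethan-1-one | O=C(c1c(OCOC)cccc1OCOC)CC1(SCCCS1)c1c(F)cc(OC)cc1OCOC
F9 | step 14 | 2-{(2S)-5-hydroxy-7-methoxy-8-[(2R)-5-methyl-2-(prop-1-en-2-yl)hex-4-en-1-yl]spiro[chromane-4,2'-[1,3]dithian]-2-yl}benzene-1,3-diol | C=C(C)[C@H](CC=C(C)C)Cc1c(OC)cc(O)c2c1O[C@H](c1c(O)cccc1O)CC21SCCCS1
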